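Readings and results stem from a simulated flask for substances that don't exist; scatter was added.

The bench chemist now asks what a flask holds at the end of the time when it is charged with equal amounts of starting material and partner.

| flask | starting material | partner | remark | time |
|---|---|---|---|---|
| winter | 0.20 M | 0.28 M | run made earlier |  |
| autumn | 0.20 M | 0.44 M | run made earlier |  |
| flask | 0.20 M | 0.200 M |  | 6.0 d |

| run | time / d | starting material / % | target / % | intermediate A / % |
|---|---|---|---|---|
| winter | 0.500 | 1.7 | 35.6 | 41.6 |
| winter | 0.833 | 1.0 | 38.0 | 36.7 |
| winter | 1.04 | 0.4 | 36.2 | 34.7 |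
| winter | 1.67 | 0 | 34.0 | 32.5 |
| winter | 2.50 | 0.1 | 32.7 | 30.5 |
| winter | 4.00 | 0 | 33.3 | 31.3 |
| winter | 6.00 | 0 | 33.0 | 30.4 |
| autumn | 0.333 | 7.4 | 39.1 | 30.3 |
| autumn | 0.833 | 0.7 | 51.0 | 15.1 |
| autumn | 1.67 | 0 | 47.6 | 6.7 |
| autumn | 2.50 | 0.3 | 45.7 | 2.6 |
| autumn | 4.00 | 0 | 47.1 | 0.6 |
| autumn | 5.00 | 0.2 | 45.9 | 0 |
| autumn | 6.00 | 0 | 47.9 | 0.5 |

(scatter of a reading: 0.5 percentage points)

- the reaction counts as stopped when no species that holds the starting material changes by six tenths of a point or more over the second half of the time

- which holds at 6.0 d: what has brought the reaction to rest, or that it has not come to rest (it is still moving / all of the starting material has reacted / forward and back rates have come level)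
- how much of the starting material has reacted by 6.0 d
- how much target there is at 6.0 d, in percent of the starting material charged
- how much intermediate A there is at 6.0 d, in percent of the starting material charged

The winter run looks contradictory. It was charged with 1.40 of partner per starting material, and its starting material reads 0 % at 6.00 d, yet intermediate A stands there at 30.4 % of the charge.

We reckon with fractions left. The fraction of starting material left gives a decay constant of 8.15 d⁻¹ in winter and 7.82 d⁻¹ in autumn, although autumn had more partner. So we take the loss of starting material to use no partner, and its half-life as read, 0.0886 d, is far shorter than the time.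

By the reading at 6.00 d in winter, 0.696 of the charge has left intermediate A. Dividing the partner charge by that gives the partner price, 2.01, the partner used per unit of charge passing beyond intermediate A, if partner is what ended winter. That clears the contradiction. Autumn's partner buys 1.09 of the charge at this price, and its intermediate A falls to 0.5 %.

Our flask's partner, the limiting reagent by this reckoning, buys 0.497, which leaves 0.503 in intermediate A. Winter's target share of what passed, 0.474, then gives 0.236 as target.

The forecast says forward and back rates have come level, with conversion 85 %, target 24 % and intermediate A 46 %, holding that “the residual probably sits at a balance”. We part from it on the starting material, because the time in our flask is 67.7 of its half-lives as read.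

The flask gives 100 % conversion against the forecast's 85 %, with target 23.7 % and intermediate A 50.1 %: all of the starting material has reacted. Partner at 6.00 d stands at 0.32 % of its charge. At our price, the 0.499 past intermediate A costs 1.00 of partner per starting material.

    partner + intermediate A ⇌ intermediate B (K = 2.40 L mol⁻¹, k = 7.90 × 10⁻⁴ L mol⁻¹ s⁻¹)
    intermediate B ⇌ intermediate C (K = 1.20, k = 1.20 × 10⁻⁴ s⁻¹)
    starting material → intermediate A (k = 8.90 × 10⁻⁵ s⁻¹)
    partner + intermediate C → target (k = 0.0100 L mol⁻¹ s⁻¹)
    target ⇌ isomer of the product (K = 1.10, k = 1.70 × 10⁻⁵ s⁻¹)

For the neighbour flask with 0.080 M of partner, the price leaves 0.801 of the charge in intermediate A. Computed, that neighbour flask holds 80.0 % intermediate A and 9.44 % target.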